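**Retrosynthetic overview**
- The target is unmasked last: one BCl3 step removes three benzyl ethers and the chelated 5-O-methyl group from a protected flavanone–flavone.
- The biaryl bond (ring B of the flavanone to C8 of the flavone) comes from a Negishi coupling, run while the flavanone C4 is still a 1,3-dithiane, so C2 cannot racemise by ring opening.
- Flavanone ring C: O1–C2 by intramolecular Mitsunobu inversion; C3–C4 by opening an (S)-aryloxirane with the 2-aryl-1,3-dithianyl carbanion (acyl anion equivalent, key step).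
- The oxirane comes from 2-bromoanisole (Friedel–Crafts, asymmetric transfer hydrogenation); the 8-iodoflavone from an iodoacetophenone via chalcone and I2/DMSO.
- Ring order: flavone pyranone (separate branch), then the flavanone pyran ring as its dithioketal, then biaryl coupling, then release of the C4 carbonyl.

Assumption: the target SMILES carries no descriptor for the biaryl axis, so the axis is treated as configurationally unspecified and no axial control is attempted.

**Step 1**
Reactants: 1 2-hydroxy-4,6-dimethoxybenzaldehyde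
Product: 2 2-(1,3-dithian-2-yl)-3,5-dimethoxyphenol
Conditions: HS(CH2)3SH (1.2 equiv), BF3·OEt2 (0.5 equiv), CH2Cl2, 0 °C to rt
Reagents that add atoms: propane-1,3-dithiol, SCCCS
Why: Lewis-acid-catalysed dithioacetalisation of the aldehyde gives the 2-aryl-1,3-dithiane whose C–H is the latent acyl anion (Corey–Seebach precursor); the free phenol is tolerated and no stereocentre is formed.

**Step 2**
Reactants: 3 2-bromoanisole; 4 chloroacetyl chloride
Product: 5 1-(3-bromo-4-methoxyphenyl)-2-chloroethan-1-one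
Conditions: AlCl3 (1.2 equiv), CH2Cl2, 0 °C to rt; then ice/1 M HCl
Reagents that add atoms: none
Why: Friedel–Crafts acylation goes para to the strongly directing methoxy group, giving the phenacyl chloride that carries C2 and C3 of the future flavanone.

**Step 3**
Reactants: 5 1-(3-bromo-4-methoxyphenyl)-2-chloroethan-1-one
Product: 7 (2S)-2-(3-bromo-4-methoxyphenyl)oxirane, via chlorohydrin 6 (not isolated)
Conditions: RuCl[(R,R)-TsDPEN](p-cymene) (0.5 mol%), HCO2H/Et3N (5:2), EtOAc, 25 °C; then 2 M aq. NaOH, i-PrOH, 0 °C to rt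
Reagents that add atoms: none
Why: Noyori–Ikariya asymmetric transfer hydrogenation with the (R,R)-TsDPEN ruthenium catalyst delivers hydride to one face of the aryl ketone to give the (S)-chlorohydrin (CH2Cl outranks aryl, hence S), and hydroxide then closes the epoxide by intramolecular Williamson displacement at CH2Cl, which leaves the stereocentre untouched.

**Step 4 (key step)**
Reactants: 2 2-(1,3-dithian-2-yl)-3,5-dimethoxyphenol; 7 (2S)-2-(3-bromo-4-methoxyphenyl)oxirane
Product: 9 2-{2-[(2R)-2-(3-bromo-4-methoxyphenyl)-2-hydroxyethyl]-1,3-dithian-2-yl}-3,5-dimethoxyphenol, via dilithio dianion 8 (not isolated)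
Conditions: n-BuLi (2.1 equiv), THF, −30 to 0 °C; then 7, −78 °C to rt; sat. aq. NH4Cl
Reagents that add atoms: none
Why: Corey–Seebach umpolung, in which the unprotected O,C-dianion places an acyl anion equivalent at the future C4 and opens the terminal CH2 of the epoxide by SN2, joining two carbons that are both electrophilic in their natural polarity (aldehyde carbon and epoxide carbon); the stereocentre is not touched, so (S)-7 gives (R)-9 (the descriptor changes only through CIP priorities), and the aryl bromide survives because the stabilised dithianyl anion does not undergo halogen–metal exchange.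

**Step 5**
Reactants: 9 2-{2-[(2R)-2-(3-bromo-4-methoxyphenyl)-2-hydroxyethyl]-1,3-dithian-2-yl}-3,5-dimethoxyphenol
Product: 10 (2S)-2-(3-bromo-4-methoxyphenyl)-5,7-dimethoxyspiro[chromane-4,2'-[1,3]dithiane]
Conditions: PPh3 (1.5 equiv), DIAD (1.5 equiv), THF (0.02 M), 0 °C to rt
Reagents that add atoms: none
Why: intramolecular Mitsunobu etherification (6-exo-tet SN2 of the phenol on the alkoxyphosphonium) closes the pyran ring with inversion, turning the (R)-carbinol into the (2S)-chroman; the meta-bromine tempers ionisation of the anisylic centre, and with C4 held as a dithioketal no chalcone-type elimination is open.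

**Step 6**
Reactants: 11 1-[2,4-bis(benzyloxy)-6-hydroxyphenyl]ethan-1-one
Product: 12 1-[4,6-bis(benzyloxy)-2-hydroxy-3-iodophenyl]ethan-1-one
Conditions: [BnNMe3][ICl2] (1.05 equiv), NaHCO3, CH2Cl2/MeOH, rt
Reagents that add atoms: benzyltrimethylammonium dichloroiodate, C[N+](C)(C)Cc1ccccc1.Cl[I-]Cl
Why: electrophilic aromatic iodination is directed ortho to the free, hydrogen-bonded phenol, giving the 3-iodo ketone whose iodine becomes C8–I of the flavone.

**Step 7**
Reactants: 12 1-[4,6-bis(benzyloxy)-2-hydroxy-3-iodophenyl]ethan-1-one; 13 4-(benzyloxy)benzaldehyde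
Product: 14 (2E)-1-[4,6-bis(benzyloxy)-2-hydroxy-3-iodophenyl]-3-[4-(benzyloxy)phenyl]prop-2-en-1-one
Conditions: KOH (50% aq., 6 equiv), EtOH/THF, rt; then 1 M HCl
Reagents that add atoms: none
Why: Claisen–Schmidt condensation (aldol addition, then E1cB dehydration) gives the E-chalcone cleanly because the aldehyde partner cannot enolise.

**Step 8**
Reactants: 14 (2E)-1-[4,6-bis(benzyloxy)-2-hydroxy-3-iodophenyl]-3-[4-(benzyloxy)phenyl]prop-2-en-1-one
Product: 15 5,7-bis(benzyloxy)-2-[4-(benzyloxy)phenyl]-8-iodo-4H-chromen-4-one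
Conditions: I2 (10 mol%), DMSO, 130 °C
Reagents that add atoms: none
Why: iodine-catalysed oxidative cyclisation in DMSO (oxa-Michael closure through the only free phenol, α-iodination and loss of HI, which DMSO reoxidises) gives the flavone with the iodine fixed at C8.

**Step 9**
Reactants: 10 (2S)-2-(3-bromo-4-methoxyphenyl)-5,7-dimethoxyspiro[chromane-4,2'-[1,3]dithiane]; 15 5,7-bis(benzyloxy)-2-[4-(benzyloxy)phenyl]-8-iodo-4H-chromen-4-one
Product: 18 5,7-bis(benzyloxy)-2-[4-(benzyloxy)phenyl]-8-{5-[(2S)-5,7-dimethoxyspiro[chromane-4,2'-[1,3]dithian]-2-yl]-2-methoxyphenyl}-4H-chromen-4-one, via aryllithium 16 (not isolated), via arylzinc chloride 17 (not isolated)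
Conditions: n-BuLi (1.05 equiv), THF, −78 °C; ZnCl2 (1.2 equiv), −78 °C to rt; then 15, Pd2(dba)3 (2.5 mol%), SPhos (10 mol%), THF, 60 °C
Reagents that add atoms: none
Why: Negishi coupling, in which bromine–lithium exchange and transmetalation give a non-basic arylzinc that couples with the hindered aryl iodide under zerovalent palladium/SPhos to form the tri-ortho-substituted biaryl; the flavone carbonyl tolerates the zinc reagent, and with C4 still a dithioketal the C2 stereocentre has no retro-oxa-Michael pathway.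

**Step 10**
Reactants: 18 5,7-bis(benzyloxy)-2-[4-(benzyloxy)phenyl]-8-{5-[(2S)-5,7-dimethoxyspiro[chromane-4,2'-[1,3]dithian]-2-yl]-2-methoxyphenyl}-4H-chromen-4-one
Product: 19 5,7-bis(benzyloxy)-2-[4-(benzyloxy)phenyl]-8-{5-[(2S)-5,7-dimethoxy-4-oxo-3,4-dihydro-2H-chromen-2-yl]-2-methoxyphenyl}-4H-chromen-4-one
Conditions: MeI (20 equiv), CaCO3, MeCN/H2O (9:1), 45 °C
Reagents that add atoms: water, O
Why: alkylative dethioketalisation (S-methylation, then hydrolysis of the sulfonium, helped by the electron-rich aryl ring) releases the C4 ketone under buffered, near-neutral conditions that do not open the pyranone, so C2 stays (S).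

**Step 11**
Reactants: 19 5,7-bis(benzyloxy)-2-[4-(benzyloxy)phenyl]-8-{5-[(2S)-5,7-dimethoxy-4-oxo-3,4-dihydro-2H-chromen-2-yl]-2-methoxyphenyl}-4H-chromen-4-one
Product: 20 (2S)-2-{3-[5,7-dihydroxy-2-(4-hydroxyphenyl)-4-oxo-4H-chromen-8-yl]-4-methoxyphenyl}-5-hydroxy-7-methoxy-2,3-dihydro-4H-chromen-4-one
Conditions: BCl3 (10 equiv), C6HMe5 (10 equiv), CH2Cl2, −78 to 0 °C; then H2O
Reagents that add atoms: none
Why: chelation-controlled Lewis acid dealkylation, in which BCl3 with pentamethylbenzene as benzyl-cation scavenger cleaves the three benzyl ethers at low temperature and, through the six-membered chelate with the C4 carbonyl, only the peri 5-methoxy group, leaving the two non-chelated methyl ethers and the C2 stereocentre intact.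

**Compound list**
1 | 2-hydroxy-4,6-dimethoxybenzaldehyde | COc1cc(O)c(C=O)c(OC)c1 | starting material
2 | 2-(1,3-dithian-2-yl)-3,5-dimethoxyphenol | COc1cc(O)c(C2SCCCS2)c(OC)c1 | intermediate
3 | 2-bromoanisole | COc1ccccc1Br | starting material
4 | chloroacetyl chloride | ClCC(Cl)=O | starting material
5 | 1-(3-bromo-4-methoxyphenyl)-2-chloroethan-1-one | COc1ccc(C(=O)CCl)cc1Br | intermediate
6 | (1S)-1-(3-bromo-4-methoxyphenyl)-2-chloroethan-1-ol | COc1ccc([C@H](O)CCl)cc1Br | intermediate
7 | (2S)-2-(3-bromo-4-methoxyphenyl)oxirane | COc1ccc([C@H]2CO2)cc1Br | intermediate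
8 | lithium 2-(2-lithio-1,3-dithian-2-yl)-3,5-dimethoxyphenolate | [Li]Oc1cc(OC)cc(OC)c1C1([Li])SCCCS1 | intermediate
9 | 2-{2-[(2R)-2-(3-bromo-4-methoxyphenyl)-2-hydroxyethyl]-1,3-dithian-2-yl}-3,5-dimethoxyphenol | COc1cc(O)c(C2(C[C@@H](O)c3ccc(OC)c(Br)c3)SCCCS2)c(OC)c1 | intermediate
10 | (2S)-2-(3-bromo-4-methoxyphenyl)-5,7-dimethoxyspiro[chromane-4,2'-[1,3]dithiane] | COc1cc(OC)c2c(c1)O[C@H](c1ccc(OC)c(Br)c1)CC21SCCCS1 | intermediate
11 | 1-[2,4-bis(benzyloxy)-6-hydroxyphenyl]ethan-1-one | CC(=O)c1c(O)cc(OCc2ccccc2)cc1OCc1ccccc1 | starting material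
12 | 1-[4,6-bis(benzyloxy)-2-hydroxy-3-iodophenyl]ethan-1-one | CC(=O)c1c(O)c(I)c(OCc2ccccc2)cc1OCc1ccccc1 | intermediate
13 | 4-(benzyloxy)benzaldehyde | O=Cc1ccc(OCc2ccccc2)cc1 | starting material
14 | (2E)-1-[4,6-bis(benzyloxy)-2-hydroxy-3-iodophenyl]-3-[4-(benzyloxy)phenyl]prop-2-en-1-one | O=C(/C=C/c1ccc(OCc2ccccc2)cc1)c1c(O)c(I)c(OCc2ccccc2)cc1OCc1ccccc1 | intermediate
15 | 5,7-bis(benzyloxy)-2-[4-(benzyloxy)phenyl]-8-iodo-4H-chromen-4-one | O=c1cc(-c2ccc(OCc3ccccc3)cc2)oc2c(I)c(OCc3ccccc3)cc(OCc3ccccc3)c12 | intermediate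
16 | (2S)-2-(3-lithio-4-methoxyphenyl)-5,7-dimethoxyspiro[chromane-4,2'-[1,3]dithiane] | COc1cc(OC)c2c(c1)O[C@H](c1ccc(OC)c([Li])c1)CC21SCCCS1 | intermediate
17 | chlorido{5-[(2S)-5,7-dimethoxyspiro[chromane-4,2'-[1,3]dithian]-2-yl]-2-methoxyphenyl}zinc | COc1cc(OC)c2c(c1)O[C@H](c1ccc(OC)c([Zn]Cl)c1)CC21SCCCS1 | intermediate
18 | 5,7-bis(benzyloxy)-2-[4-(benzyloxy)phenyl]-8-{5-[(2S)-5,7-dimethoxyspiro[chromane-4,2'-[1,3]dithian]-2-yl]-2-methoxyphenyl}-4H-chromen-4-one | COc1cc(OC)c2c(c1)O[C@H](c1ccc(OC)c(-c3c(OCc4ccccc4)cc(OCc4ccccc4)c4c(=O)cc(-c5ccc(OCc6ccccc6)cc5)oc34)c1)CC21SCCCS1 | intermediate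
19 | 5,7-bis(benzyloxy)-2-[4-(benzyloxy)phenyl]-8-{5-[(2S)-5,7-dimethoxy-4-oxo-3,4-dihydro-2H-chromen-2-yl]-2-methoxyphenyl}-4H-chromen-4-one | COc1cc(OC)c2c(c1)O[C@H](c1ccc(OC)c(-c3c(OCc4ccccc4)cc(OCc4ccccc4)c4c(=O)cc(-c5ccc(OCc6ccccc6)cc5)oc34)c1)CC2=O | intermediate
20 | (2S)-2-{3-[5,7-dihydroxy-2-(4-hydroxyphenyl)-4-oxo-4H-chromen-8-yl]-4-methoxyphenyl}-5-hydroxy-7-methoxy-2,3-dihydro-4H-chromen-4-one | COc1cc(O)c2c(c1)O[C@H](c1ccc(OC)c(-c3c(O)cc(O)c4c(=O)cc(-c5ccc(O)cc5)oc34)c1)CC2=O | target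

**Step count and risks**
Total steps: 11. Longest linear sequence: 7 steps (steps 2, 3, 4, 5, 9, 10, 11, from 2-bromoanisole).

Step 4 is at risk because the C-lithiation next to a phenoxide and two ortho substituents may be incomplete, and the hindered dianion may open the acid-labile anisyl epoxide only sluggishly. The fallback sets out from 2 and returns at 9. The phenol is capped with SEMCl/i-Pr2NEt to give 2-(4,6-dimethoxy-2-{[2-(trimethylsilyl)ethoxy]methoxy}phenyl)-1,3-dithiane F1. Its mono-anion (n-BuLi, THF, −30 °C), a cleaner nucleophile with a chelating ortho oxygen, opens 7 to give (1R)-1-(3-bromo-4-methoxyphenyl)-2-[2-(4,6-dimethoxy-2-{[2-(trimethylsilyl)ethoxy]methoxy}phenyl)-1,3-dithian-2-yl]ethan-1-ol F2. Bu4NF in DMPU at 60 °C then frees the phenol to give 9.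

Step 5 is at risk because the alkoxyphosphonium of an anisylic carbinol can ionise (loss of ee) or eliminate. The fallback sets out from 2 and 6 (step 3 stopped before the hydroxide treatment) and returns at 10, with the two ring bonds made in the opposite order. An intermolecular Mitsunobu reaction of 2 with 6 (PPh3, DIAD, toluene) inverts the carbinol, where the β-chlorine suppresses ionisation, and gives 2-{2-[(1R)-1-(3-bromo-4-methoxyphenyl)-2-chloroethoxy]-4,6-dimethoxyphenyl}-1,3-dithiane F3. LiN(i-Pr)2 in THF/DMPU (−78 to 0 °C) then closes the ring by 6-exo-tet alkylation of the dithianyl anion at CH2Cl, giving 10 without touching the stereocentre.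

Step 9 is at risk because the aryl iodide is doubly ortho-substituted, the dithiane can bind palladium, and an organolithium is generated on an advanced intermediate. The fallback sets out from 10 and returns at 18, using boron instead of zinc. Miyaura borylation (Pd(dppf)Cl2, B2pin2, KOAc, dioxane, 90 °C) gives 2-{5-[(2S)-5,7-dimethoxyspiro[chromane-4,2'-[1,3]dithian]-2-yl]-2-methoxyphenyl}-4,4,5,5-tetramethyl-1,3,2-dioxaborolane F4. Suzuki–Miyaura coupling with 15 (Pd(OAc)2, SPhos, K3PO4, toluene/H2O, 90 °C) gives 18; the basic medium is harmless because C4 is still the dithioketal.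

**Further compounds**
F1 | step 4 | 2-(4,6-dimethoxy-2-{[2-(trimethylsilyl)ethoxy]methoxy}phenyl)-1,3-dithiane | COc1cc(OC)c(C2SCCCS2)c(OCOCC[Si](C)(C)C)c1
F2 | step 4 | (1R)-1-(3-bromo-4-methoxyphenyl)-2-[2-(4,6-dimethoxy-2-{[2-(trimethylsilyl)ethoxy]methoxy}phenyl)-1,3-dithian-2-yl]ethan-1-ol | COc1cc(OC)c(C2(C[C@@H](O)c3ccc(OC)c(Br)c3)SCCCS2)c(OCOCC[Si](C)(C)C)c1
F3 | step 5 | 2-{2-[(1R)-1-(3-bromo-4-methoxyphenyl)-2-chloroethoxy]-4,6-dimethoxyphenyl}-1,3-dithiane | COc1cc(OC)c(C2SCCCS2)c(c1)O[C@@H](CCl)c1ccc(OC)c(Br)c1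
F4 | step 9 | 2-{5-[(2S)-5,7-dimethoxyspiro[chromane-4,2'-[1,3]dithian]-2-yl]-2-methoxyphenyl}-4,4,5,5-tetramethyl-1,3,2-dioxaborolane | COc1cc(OC)c2c(c1)O[C@H](c1ccc(OC)c(B3OC(C)(C)C(C)(C)O3)c1)CC21SCCCS1
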